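**Retrosynthetic overview**
- The strategy rests on the bromine at C6' of ring B. It sits ortho to the ether carbon C1' and meta to the C2' oxygen, a site electrophilic bromination does not reach because it goes para to the C2' oxygen (C5'). C6' is therefore brought in as a ready-made C–Br carbon.
- Target 14 ← O-demethylation of 12 ← twofold bromination of diaryl ether 10, para to each methoxy group (C4 of ring A, C5' of ring B).
- 10 ← one-carbon ring expansion: dibromocarbene from bromoform 7 is inserted between C1' and C5' of the cyclopentenyl aryl ether ketal 6, and the ring aromatizes by loss of HBr and methanol.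
- 6 ← ketalization of 2-aryloxy enone 5 ← guaiacol 3 + epoxy ketone 2 ← cyclopent-2-en-1-one 1.
- Ring order: ring A is bought (guaiacol); ring B is made last, from the five-membered carbocycle.

Key step: step 4

Remark: the target has no stereocenter; 2, 4 and 8 are racemic (one enantiomer is drawn) and their stereocenters are removed later in the route.

**Route**

Step 1
Reactants: 1 cyclopent-2-en-1-one
Product: 2 rac-6-oxabicyclo[3.1.0]hexan-2-one (2,3-epoxycyclopentanone)
Conditions: 30% aq H2O2, NaOH (cat.), MeOH, −5 to 0 °C
Reagents that add atoms: hydrogen peroxide (OO)
Why: Weitz–Scheffer nucleophilic epoxidation of the enone (conjugate addition of hydroperoxide, then ring closure of the enolate on O–O); the epoxide is necessarily cis-fused and racemic, and both stereocenters are removed in step 2.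

Step 2
Reactants: 2 rac-6-oxabicyclo[3.1.0]hexan-2-one; 3 guaiacol
Product: 5 2-(2-methoxyphenoxy)cyclopent-2-en-1-one, via β-hydroxy ketone 4 (not isolated)
Conditions: KH (0.2 equiv), THF/DMPU, 65 °C
Reagents that add atoms: none
Why: The phenoxide should open the epoxy ketone by SN2 attack at the carbonyl-activated α-carbon (inversion, trans-hydroxy ether 4), and E1cB loss of water from the β-hydroxy ketone then gives the 2-aryloxy enone and regenerates the base; this is the established preparation of 2-aryloxy cycloalkenones from epoxy ketones and phenols.

Step 3
Reactants: 5 2-(2-methoxyphenoxy)cyclopent-2-en-1-one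
Product: 6 1-[(5,5-dimethoxycyclopent-1-en-1-yl)oxy]-2-methoxybenzene
Conditions: MeOSiMe3 (2.5 equiv), Me3SiOSO2CF3 (5 mol%), CH2Cl2, −78 to −30 °C; then pyridine; chromatography on Et3N-deactivated silica
Reagents that add atoms: methoxytrimethylsilane (CO[Si](C)(C)C)
Why: Noyori ketalization under aprotic conditions at low temperature should convert the enone carbonyl into the dimethyl ketal without free methanol or Brønsted acid, so neither conjugate addition to C3 nor alkene migration is expected; formation of the Si–O–Si bond drives the reaction, and the basic quench protects the ionization-prone allylic ketal.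

Step 4
Reactants: 6 1-[(5,5-dimethoxycyclopent-1-en-1-yl)oxy]-2-methoxybenzene; 7 bromoform
Product: 10 1-bromo-3-methoxy-2-(2-methoxyphenoxy)benzene, via dibromocyclopropane 8 (not isolated), via bromodiene 9 (not isolated)
Conditions: CHBr3 (1.2 equiv), KOtBu (2.5 equiv), pentane, −20 °C to rt; then pyridinium p-toluenesulfonate (cat.), dry CH2Cl2, rt
Reagents that add atoms: none
Why: Dibromocarbene, formed by α-elimination from 7 with KOtBu, should add as an electrophile in a concerted [2+1] cheletropic step to the only alkene of 6, the aryl enol ether C1'=C5', giving cis-fused cyclopropane 8; the strained 6,6-dibromobicyclo[3.1.0]hexane then opens by disrotatory two-electron electrocyclic cleavage of the C1'–C5' bond with departure of the endo bromide, assisted by the aryloxy lone pair on C1', so that the new carbon C6' ends up bonded to C1' and C5' and keeps one bromine. Loss of a proton from C4' of the resulting 2-bromoallyl cation gives diene 9, and catalytic anhydrous acid ionizes the ketal to an oxocarbenium ion that is the C3'-protonated arenium ion of the product, so proton loss from C3' expels methanol and gives anisole 10. The closest known reaction type is the dihalocarbene ring expansion of cyclic enol ethers and silyl enol ethers to 2-halo dienyl ethers and 2-halo enones, and of cyclopentadienes and indenes to haloarenes. Ring B is not closed by a cyclization but arises by enlargement of the carbocycle (three-membered ring closure by cycloaddition, then cyclopropyl-to-allyl cation opening); the two stereocenters of 8 are fixed cis by the suprafacial addition and disappear on opening, so the product has none. The step needs site selectivity for the insertion and survival of the C1'–O aryl ether: the first is secured because 6 has a single electron-rich alkene and only a small excess of 7 is used, so diene 9 is not cyclopropanated again; the second because water and small alkoxides are excluded (bulky tert-butoxide, hydrocarbon solvent), so the cation loses a proton instead of being captured at C1', which would release guaiacol.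

Step 5
Reactants: 10 1-bromo-3-methoxy-2-(2-methoxyphenoxy)benzene
Product: 12 1,2-dibromo-3-(5-bromo-2-methoxyphenoxy)-4-methoxybenzene, via monobromide 11 (not isolated)
Conditions: NBS (2.1 equiv), MeCN, 0 to 40 °C
Reagents that add atoms: N-bromosuccinimide (O=C1CCC(=O)N1Br)
Why: Electrophilic aromatic bromination with NBS in acetonitrile is para-selective for anisoles; the bromine-free ring A should react first at C4 (para to its methoxy group), then ring B at C5' (para to its methoxy group and ortho to the C6' bromine), because methoxy is a stronger para director than the shared diaryl ether oxygen.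

Step 6
Reactants: 12 1,2-dibromo-3-(5-bromo-2-methoxyphenoxy)-4-methoxybenzene
Product: 14 3,4-dibromo-2-(5-bromo-2-hydroxyphenoxy)phenol, via aryl borate 13 (not isolated)
Conditions: BBr3 (3 equiv), CH2Cl2, −78 °C to rt; then H2O
Reagents that add atoms: none
Why: Lewis acid-mediated cleavage of aryl methyl ethers (boron complexation, then SN2 attack of bromide on the methyl group) should remove both methyl groups, while the diaryl ether bond and the aryl bromides are inert to BBr3; hydrolysis of the aryl borate 13 releases the bis-phenol.

**Compound list**

1 | cyclopent-2-en-1-one | O=C1C=CCC1 | starting material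
2 | rac-6-oxabicyclo[3.1.0]hexan-2-one (cis-fused 2,3-epoxycyclopentanone, racemate) | O=C1CC[C@@H]2O[C@H]12 | intermediate
3 | guaiacol (2-methoxyphenol) | COc1ccccc1O | starting material
4 | trans-3-hydroxy-2-(2-methoxyphenoxy)cyclopentan-1-one (racemate) | O=C1CC[C@H](O)[C@H]1Oc1ccccc1OC | intermediate
5 | 2-(2-methoxyphenoxy)cyclopent-2-en-1-one | COc1ccccc1OC1=CCCC1=O | intermediate
6 | 1-[(5,5-dimethoxycyclopent-1-en-1-yl)oxy]-2-methoxybenzene | COc1ccccc1OC1=CCCC1(OC)OC | intermediate
7 | bromoform | BrC(Br)Br | starting material
8 | cis-fused 6,6-dibromo-2,2-dimethoxy-1-(2-methoxyphenoxy)bicyclo[3.1.0]hexane (racemate) | COc1ccccc1O[C@]12C(Br)(Br)[C@H]1CCC2(OC)OC | intermediate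
9 | 1-[(2-bromo-6,6-dimethoxycyclohexa-1,3-dien-1-yl)oxy]-2-methoxybenzene | COc1ccccc1OC1=C(Br)C=CCC1(OC)OC | intermediate
10 | 1-bromo-3-methoxy-2-(2-methoxyphenoxy)benzene | COc1ccccc1Oc1c(OC)cccc1Br | intermediate
11 | 4-bromo-2-(2-bromo-6-methoxyphenoxy)-1-methoxybenzene | COc1ccc(Br)cc1Oc1c(OC)cccc1Br | intermediate
12 | 1,2-dibromo-3-(5-bromo-2-methoxyphenoxy)-4-methoxybenzene | COc1ccc(Br)cc1Oc1c(OC)ccc(Br)c1Br | intermediate
13 | 1,2-dibromo-4-(dibromoboryloxy)-3-[5-bromo-2-(dibromoboryloxy)phenoxy]benzene (aryl borate) | BrB(Br)Oc1ccc(Br)cc1Oc1c(OB(Br)Br)ccc(Br)c1Br | intermediate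
14 | 3,4-dibromo-2-(5-bromo-2-hydroxyphenoxy)phenol | Oc1ccc(Br)cc1Oc1c(O)ccc(Br)c1Br | target

**Summary**

Total step count: 6. Longest linear sequence: 6 steps (from 1 to 14).

**Steps most likely to fail**

Step 4 (key step). Three processes can interfere:
- slow cyclopropanation of the aryl enol ether beside the quaternary ketal carbon;
- capture of the allyl cation at C1' by an oxygen nucleophile, followed by collapse of the mixed ketal with loss of guaiacol;
- a second carbene addition to the newly formed diene.

The fallback gives up the ring expansion and builds the diaryl ether by known copper chemistry. It sets out from guaiacol 3. Ortho-selective bromination with the tert-butylamine–bromine complex (tBuNH2, Br2, toluene, −78 °C) should give 2-bromo-6-methoxyphenol F1. Ullmann coupling of F1 with 2-iodoanisole (CuI, picolinic acid, K3PO4, DMSO, 90 °C), in which the aryl iodide reacts in preference to the aryl bromide, should give the diaryl ether and return to the route at 10.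

Step 3. The allylic ketal may ionize with loss of methanol to a reactive cyclopentadiene, or methanol may add to C3, so that ketalization of the enone stalls or gives mixtures. The fallback places the ketal on the five-membered ring before the aryl ether is made; it sets out from guaiacol 3 and also bypasses steps 1 and 2.
- Cyclopentanone is α-oxidized with PhI(OAc)2 and KOH in MeOH to rac-2,2-dimethoxycyclopentan-1-ol F2.
- Buffered Dess–Martin oxidation gives 2,2-dimethoxycyclopentan-1-one F3.
- Enolization on the only enolizable side (KN(SiMe3)2, PhNTf2, THF, −78 °C) gives 5,5-dimethoxycyclopent-1-en-1-yl trifluoromethanesulfonate F4.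
- Palladium-catalysed C–O coupling of F4 with 3 (Pd2(dba)3, 2-(di-tert-butylphosphino)biphenyl, NaOtBu, toluene, 100 °C) forms the aryl enol ether and returns to the route at 6.

Step 5. Regiocontrol may be incomplete: a second bromination of ring A, or attack para to the diaryl ether oxygen, can compete with the slower bromination of the bromine-deactivated ring B. The fallback reverses the order of the last two operations and sets out from 10. BBr3 demethylation (CH2Cl2, −78 °C to rt) gives 3-bromo-2-(2-hydroxyphenoxy)phenol F5. Its two free phenols direct more strongly, and para-selective monobromination of each with tetrabutylammonium tribromide (nBu4NBr3, 2 equiv, CH2Cl2/MeOH, rt) should return to the route at the target 14.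

**Further compounds**

F1 | step 4 | 2-bromo-6-methoxyphenol | COc1cccc(Br)c1O
F2 | step 3 | rac-2,2-dimethoxycyclopentan-1-ol | COC1(OC)CCC[C@H]1O
F3 | step 3 | 2,2-dimethoxycyclopentan-1-one | COC1(OC)CCCC1=O
F4 | step 3 | 5,5-dimethoxycyclopent-1-en-1-yl trifluoromethanesulfonate | COC1(OC)CCC=C1OS(=O)(=O)C(F)(F)F
F5 | step 5 | 3-bromo-2-(2-hydroxyphenoxy)phenol | Oc1ccccc1Oc1c(O)cccc1Br
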